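## Structural features

The target is a 1H-isochromen-1-one (isocoumarin): benzo ring A is fused through C4a and C8a to the enol-lactone ring B (C1 carbonyl, O2, C3, C4), and C3 carries an n-pentyl chain. Ring A has a free hydroxyl at C6 and, at C8, an ether oxygen that joins it to ring C. Ring C is a 2,4-dihydroxy-6-pentylphenyl group, that is, an olivetol nucleus oxygenated at the carbon lying between one hydroxyl and the pentyl chain. There is no stereocentre, so no configuration has to be set or protected. The fragile parts are the enol lactone, which hydroxide or alkoxide opens to a keto acid, and ring C, whose 1,2,4-trioxygenated pattern makes the free phenol easy to oxidise to a quinone. The real difficulty is the diaryl ether: its oxygen sits between C8, flanked by the carbonyl-bearing C8a, and C1', flanked by a hydroxyl and a pentyl group, so a late arylation would have to join two crowded, electron-rich carbons. The key step uses the fact that ring A (C4a, C5, C6, C7, C8, C8a) has carbon substituents only on the neighbours C4a and C8a and oxygen on C6 and C8, so that C5–C8 map onto C3–C6 of a 4,6-dioxygenated 2-pyranone and C4a–C8a onto the two carbons of an alkyne that already carries the future C1 carboxyl and the future C4–C3–pentyl unit.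

## Logic of the disconnections

23 is traced back to 22 by turning the three phenolic O–H bonds into O–CH3 bonds. Free phenols would be deprotonated by every base used and the free ring C would oxidise; methyl ethers tolerate amide base, 150 °C and the Ph3PAuCl/AgOSO2CF3 catalyst. The demand on the forward step is a triple ether cleavage that spares the lactone and the diaryl ether.

22 is cut at the O2–C3 bond of ring B, giving 21. Ring B becomes a carboxyl group and an internal alkyne on neighbouring ring carbons, both of which one dienophile can deliver. The forward step must close 6-endo onto the alkyne carbon remote from the ring, not 5-exo.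

21 is traced back to its methyl ester 20, because the acid function has to pass through the thermal ring-forming step as an ester that activates the dienophile. The forward demand is hydrolysis of a benzoate with two ortho substituents, which calls for heating.

20 is cut at C4a–C5 and C8–C8a. Ring A disappears and, by way of 19, two pieces of similar size remain, 12 and 18. This is the main simplification: the aromatic ring, its full substitution pattern and the position of the ether oxygen all come from one cycloaddition with loss of CO2. The forward step must place the ester carbon next to the aryloxy carbon and must use the ester-conjugated triple bond of 18, not the distal one.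

12 is cut at the bond between its C6 and the ether oxygen, giving 5 and 11. The hindered diaryl ether is thus made while one "aryl" partner is still an electrophilic chloropyranone, by addition–elimination and not by arylation of an arene. The forward step needs dry, weakly basic conditions, because 12 is an activated acyl derivative.

5 is traced back to 4 by removing the O-methyl group, and 4, through 3 and 2, to two molecules of 1. All five ring carbons, the chlorine and both oxygens of the pyranone come from one cheap reagent. The demands are selective hydrolysis of the exocyclic acyl chloride of 2 in the presence of the C6 chloride, and methylation on O4, not on C3 or the lactone oxygen.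

11 is traced back through 10 to 9 (C–O for C–CHO), then through 8 to 7 (removal of the formyl carbon) and to 6 (removal of the two methyl groups). The extra ring C oxygen is introduced as a formyl group, which electrophilic substitution places exactly at the carbon para to one methoxy and ortho to the pentyl chain. The demand is aryl, not hydride, migration in the peracid step.

18 is cut between the ester carbon and C2, giving 17 and, one proton richer, 16. 16 is traced back to 15 by adding H and Cl across its terminal triple bond, and 15 to 13 and 14 by cutting the bond from the enyne to the heptynyl carbon. The ester is attached last, by acylation of an acetylide at low temperature. A CuCl/amine coupling of a halopropiolate ester is avoided because primary amines add to such esters. The demand is Z geometry in 15, so that hydrogen and chlorine stand anti for elimination.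

## Other disconnections considered

Alternative 1: The cut lies in ring C, at C5'–C6' and C3'–C4'. In the forward direction NaOMe would add dimethyl malonate A3 to the beta-carbon of the enone (3Z)-3-[(6-methoxy-1-oxo-3-pentyl-1H-isochromen-8-yl)oxy]non-3-en-2-one A2. The methyl ketone enolate of the adduct would then attack one of the ester groups that came from A3, giving the cyclohexane-1,3-dione methyl 3-[(6-methoxy-1-oxo-3-pentyl-1H-isochromen-8-yl)oxy]-4,6-dioxo-2-pentylcyclohexane-1-carboxylate A1, racemic and all-trans. Hydrolysis, decarboxylation, dehydrogenation to the resorcinol and one demethylation would follow.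
- In its favour: ring C is assembled from A2 and the bulk chemical A3 by the classic route to 5-alkylresorcinols, and the ether oxygen is already on the chain. No oxidation of an olivetol ring and no handling of the air-sensitive phenol 11 are needed; on this point it is better than the chosen plan. Like the chosen plan it avoids a hindered arene arylation; on that point the two are equal.
- Against it here: A2 must be made from 8-hydroxy-6-methoxy-3-pentyl-1H-isochromen-1-one A4, whose hydroxyl is hydrogen-bonded to the lactone carbonyl and is a poor nucleophile. Methoxide would open the enol lactone of A2 and of A1, which then has to be re-closed. The three stereocentres of A1 are made only to be destroyed. The aromatising oxidation must be run in the presence of the electron-rich ring A and the C3–C4 double bond, both open to halogenation or reduction.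
- Comparison: on mechanism, the ionic annulation with A3 runs at a lower temperature than the thermal cycloaddition, but it needs a strong nucleophilic base that the chosen neutral pericyclic step does not. On step economy, at least four operations follow A1 and the syntheses of A4 and A2 come before it, so it should be longer than the chosen twelve steps.

Alternative 2: The cut is the C4a–C8a bond of ring A. In the forward direction mild base would deprotonate the methylene between the ester and the aryloxy enol ether of methyl (3E)-3-(2,4-dimethoxy-6-pentylphenoxy)-5,7-dioxo-8-(2-pentyl-1,3-dioxolan-2-yl)oct-3-enoate A6. The carbanion would add to the C4a ketone, and dehydration with enolisation would give methyl 2-(2,4-dimethoxy-6-pentylphenoxy)-4-hydroxy-6-[(2-pentyl-1,3-dioxolan-2-yl)methyl]benzoate A5.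
- In its favour: the ring closes at ambient temperature, and the substitution pattern of ring A is written into the chain. A5 carries a masked C3 ketone, so one acid treatment would unmask it and close the lactone with no 6-endo/5-exo question and no Ph3PAuCl catalyst. On the endgame it is the equal of the chosen plan or slightly better.
- Against it here: A6 is a polycarbonyl chain with three different acidic methylene groups, and the one between the two ketones is the most acidic. Claisen closure onto the ester and O-cyclisation to a pyranone therefore compete with the wanted aldol. The aryloxy enol ether must also be made with E geometry, so that C8a and C6 are cis, from the same hindered phenol. The linear assembly of A6 is long and passes through sensitive beta-polycarbonyl compounds.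
- Comparison: both plans build ring A and attach the ether oxygen to an sp2 carbon before ring A is aromatic, so they are equal on structure. On mechanism, the aldol leading to A5 is reversible and its selectivity rests on relative acidities, whereas the cycloaddition is directed by the polarisation of both partners. On step economy, the convergent chosen route should reach the benzoate stage in fewer steps.

Alternative 3: The cut is the C1'–C6' bond of ring C. In the forward direction aqueous Ba(OH)2 would open the 4-pyranone of 6-methoxy-8-[(4-oxo-6-pentyl-4H-pyran-2-yl)methoxy]-3-pentyl-1H-isochromen-1-one A8 to the triketone 1-[(6-methoxy-1-oxo-3-pentyl-1H-isochromen-8-yl)oxy]undecane-2,4,6-trione A9. Its aryloxymethylene carbon would add to the pentyl ketone and dehydrate to 8-(2,4-dihydroxy-6-pentylphenoxy)-6-methoxy-3-pentyl-1H-isochromen-1-one A7.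
- In its favour: the pyranone-to-resorcinol recyclisation is a well-known polyketide-type reaction. Ring C of A7 arrives with both hydroxyls free and the oxygen in the right place, so A7 has only one methyl ether left to cleave. On protecting-group economy in the last step it is better than the chosen plan.
- Against it here: hot aqueous Ba(OH)2 would saponify the isocoumarin lactone. A9 can also close the other way, with the pentyl alpha-methylene attacking the aryloxymethyl ketone, which would give an isomer of A7. A8 requires alkylation of the poorly nucleophilic 8-hydroxy-6-methoxy-3-pentyl-1H-isochromen-1-one A4, which needs its own isocoumarin synthesis, with 2-(bromomethyl)-6-pentyl-4H-pyran-4-one A10, and A10 must be made separately as well.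
- Comparison: on structure, this plan builds ring C last on a finished isocoumarin, whereas the chosen plan builds ring A on a finished ring C, where the lactone is not yet present to be damaged. On mechanism, the regiochemistry here depends on which of two enolates forms and cyclises. On step economy, the two building blocks A4 and A10 plus alkylation, recyclisation and demethylation of A7 should come out equal to or longer than the chosen route.

Key step: step 9

Remark on the chemistry: the target has no stereocentre. The only stereogenic compound of the route, the bridged adduct 19, is racemic, is drawn as one enantiomer and loses both stereocentres in the step that forms it.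

## Steps

Step 1
Reactants: 1 malonyl dichloride (two molecules)
Product: 4 6-chloro-4-hydroxy-2H-pyran-2-one, via acid chloride 2 (not isolated), via carboxylic acid 3 (not isolated)
Conditions: neat, rt, 3 d (−HCl); then H2O (1 equiv), 1,4-dioxane, 50 °C (−CO2)
Reagents that add atoms: none
Why: Self-condensation of the bis-acid chloride (C-acylation of one molecule by another, then lactonisation through the enolised acyl chloride) is the established entry to this chloropyranone ring. The exocyclic acyl chloride of 2 is far more electrophilic than the vinylogous C6–Cl, so one equivalent of water should hydrolyse it selectively, and the vinylogous beta-keto acid 3 decarboxylates on gentle warming.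

Step 2
Reactants: 4 6-chloro-4-hydroxy-2H-pyran-2-one
Product: 5 6-chloro-4-methoxy-2H-pyran-2-one
Conditions: Me2SO4, K2CO3, acetone, rt
Reagents that add atoms: dimethyl sulfate, COS(=O)(=O)OC
Why: O-Alkylation of the ambident 4-pyranolate (Williamson type): a hard methylating agent should react at the exocyclic O4, which keeps the conjugated 2-pyranone, and not at C3 or the lactone oxygen. The delocalised anion of 4 is a weak nucleophile toward the C6–Cl of the product at room temperature, so self-condensation should stay minor.

Step 3
Reactants: 6 olivetol (5-pentylbenzene-1,3-diol)
Product: 7 1,3-dimethoxy-5-pentylbenzene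
Conditions: MeI, K2CO3, DMF, rt
Reagents that add atoms: iodomethane, CI
Why: Williamson ether synthesis on both phenolic hydroxyls. Methyl ethers are chosen because they survive amide base, 150 °C and the Ph3PAuCl/AgOSO2CF3 catalyst and can be removed together with the ring A methyl ether at the end.

Step 4
Reactants: 7 1,3-dimethoxy-5-pentylbenzene
Product: 9 2,4-dimethoxy-6-pentylbenzaldehyde, via aryl iminium chloride 8 (not isolated)
Conditions: POCl3, DMF, 0 → 60 °C; then aq. NaOAc
Reagents that add atoms: N,N-dimethylformamide, CN(C)C=O; water, O
Why: Vilsmeier–Haack formylation: the chloroiminium electrophile should attack the position para to one methoxy and ortho to the other, which is less shielded than the carbon between the two methoxy groups. Hydrolysis of iminium salt 8 on work-up gives the aldehyde.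

Step 5
Reactants: 9 2,4-dimethoxy-6-pentylbenzaldehyde
Product: 11 2,4-dimethoxy-6-pentylphenol, via aryl formate 10 (not isolated)
Conditions: mCPBA, CH2Cl2, 0 °C → rt; then K2CO3 (cat.), MeOH, rt
Reagents that add atoms: 3-chloroperoxybenzoic acid (mCPBA), O=C(OO)c1cccc(Cl)c1
Why: Baeyer–Villiger oxidation of an electron-rich benzaldehyde (Dakin type): the aryl group, activated by ortho and para methoxy groups, should migrate in preference to hydride, and catalytic carbonate in methanol transesterifies formate 10 to the phenol. 11 is kept under nitrogen because the 1,2,4-trioxygenated ring is easily oxidised.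

Step 6
Reactants: 5 6-chloro-4-methoxy-2H-pyran-2-one, 11 2,4-dimethoxy-6-pentylphenol
Product: 12 6-(2,4-dimethoxy-6-pentylphenoxy)-4-methoxy-2H-pyran-2-one
Conditions: Cs2CO3, MeCN, 0 °C → rt, N2
Reagents that add atoms: none
Why: Addition–elimination (vinylogous acyl substitution): the phenoxide of 11 adds to C6, the chlorine-bearing end of the dienyl lactone, and chloride is expelled. Attack at the lactone carbonyl instead would open the ring, lose chloride to a dienyl ketene and re-close by oxa-6π electrocyclisation to the same compound, because that path merely exchanges C2 and C6, so both modes of attack converge on 12. The base is weak and anhydrous, which protects the activated acyl product from hydrolysis.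

Step 7
Reactants: 13 1-heptyne, 14 (Z)-1,2-dichloroethene
Product: 15 (Z)-1-chloronon-1-en-3-yne
Conditions: Pd(PPh3)4 (cat.), CuI (cat.), n-BuNH2, Et2O, rt; 14 in fivefold excess
Reagents that add atoms: none
Why: Sonogashira coupling of a terminal alkyne with a vinyl chloride that is activated by the second chlorine. The excess of 14 suppresses double coupling, and the geometry is retained, which places the remaining vinylic hydrogen anti to chlorine for the next step.

Step 8
Reactants: 15 (Z)-1-chloronon-1-en-3-yne
Product: 18 methyl deca-2,4-diynoate, via nona-1,3-diyne 16 (not isolated), via lithium diynide 17 (not isolated)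
Conditions: LiN(i-Pr)2 (2.1 equiv), THF, −78 °C; then transfer into ClCO2Me (3 equiv), THF, −78 → 0 °C
Reagents that add atoms: methyl chloroformate, COC(=O)Cl
Why: Dehydrochlorination followed by acetylide acylation: the first equivalent of amide effects anti E2 elimination to the terminal diyne 16 and the second deprotonates it to 17, which is added to excess chloroformate so that the reaction stops at the ynoate. Only hindered diisopropylamine is present, at low temperature, so conjugate addition to the electrophilic diynoate is not expected.

Step 9
Reactants: 12 6-(2,4-dimethoxy-6-pentylphenoxy)-4-methoxy-2H-pyran-2-one, 18 methyl deca-2,4-diynoate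
Product: 20 methyl 2-(2,4-dimethoxy-6-pentylphenoxy)-6-(hept-1-yn-1-yl)-4-methoxybenzoate, via bridged lactone adduct 19 (not isolated)
Conditions: 18 (2 equiv), BHT (cat.), o-xylene, 150 °C, sealed tube (−CO2)
Reagents that add atoms: none
Why: The C3=C4–C5=C6 diene of 12, made electron-rich by the 4-methoxy group and the two oxygens on C6, should add in a normal-electron-demand [4+2] cycloaddition to the ester-conjugated triple bond of 18, giving the 2-oxabicyclo[2.2.2]octadienone 19. At the reaction temperature 19 should lose its lactone bridge as CO2 by retro-[4+2] cycloreversion, which is irreversible and gives benzoate 20 directly at the aromatic oxidation level. The closest known reaction type is the thermal Diels–Alder/CO2-extrusion of 2-pyranones with acetylenic esters to give benzoates. Ring A is closed by an intermolecular, concerted but asynchronous cycloaddition that forms C4a–C5 and C8–C8a in one event, not by cyclisation of a chain. No stereocentre has to be controlled, since the two bridgeheads of racemic 19 become sp2 carbons when CO2 leaves. The step needs the ester carbon to end next to the aryloxy carbon: pyranone C3 is the nucleophilic diene terminus and the beta-carbon of the ynoate the electrophilic one, so this bond leads, with charge developing on C6 (stabilised by two oxygens) and on the ester alpha-carbon. The step also needs reaction at the proximal triple bond, which alone is directly activated by the ester, whereas the distal one carries an alkyl group. The product is no longer a diene and its remaining alkyne is unactivated, so a second addition is not expected; the excess of 18 and the radical inhibitor are there to offset thermal loss of the diynoate.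

Step 10
Reactants: 20 methyl 2-(2,4-dimethoxy-6-pentylphenoxy)-6-(hept-1-yn-1-yl)-4-methoxybenzoate
Product: 21 2-(2,4-dimethoxy-6-pentylphenoxy)-6-(hept-1-yn-1-yl)-4-methoxybenzoic acid
Conditions: KOH, MeOH/THF/H2O, 65 °C; then aq. HCl
Reagents that add atoms: potassium hydroxide, [K+].[OH-]
Why: Saponification by acyl–oxygen cleavage. The ester has two ortho substituents, hence the heating, and the aryl ethers and the internal alkyne are inert to aqueous hydroxide.

Step 11
Reactants: 21 2-(2,4-dimethoxy-6-pentylphenoxy)-6-(hept-1-yn-1-yl)-4-methoxybenzoic acid
Product: 22 8-(2,4-dimethoxy-6-pentylphenoxy)-6-methoxy-3-pentyl-1H-isochromen-1-one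
Conditions: Ph3PAuCl (5 mol %), AgOSO2CF3 (5 mol %), CH2Cl2, rt
Reagents that add atoms: none
Why: Cycloisomerisation of a 2-alkynylbenzoic acid catalysed by Ph3PAuCl/AgOSO2CF3 (6-endo-dig oxycyclisation). Cationic monovalent gold, freed from Ph3PAuCl by AgOSO2CF3, activates the triple bond; the carboxyl oxygen attacks the alkyne carbon remote from the ring, the more electrophilic one through conjugation with the carboxyl-bearing arene, and protodeauration gives the isocoumarin. The soft catalyst should leave the aryl ethers untouched.

Step 12
Reactants: 22 8-(2,4-dimethoxy-6-pentylphenoxy)-6-methoxy-3-pentyl-1H-isochromen-1-one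
Product: 23 8-(2,4-dihydroxy-6-pentylphenoxy)-6-hydroxy-3-pentyl-1H-isochromen-1-one (target)
Conditions: BBr3 (6 equiv), CH2Cl2, −78 °C → rt; then H2O
Reagents that add atoms: none
Why: Lewis-acid cleavage of aryl methyl ethers: BBr3 complexes each methoxy oxygen and bromide removes the methyl group by SN2, a path closed to the diaryl ether, which has no sp3 carbon on oxygen. The lactone only coordinates reversibly and should be recovered intact on aqueous work-up, which is done cold and air-free because ring C is then an oxidisable phenol.

## Compound list

1 | malonyl dichloride | O=C(Cl)CC(Cl)=O | starting material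
2 | 6-chloro-4-hydroxy-2-oxo-2H-pyran-3-carbonyl chloride | O=C(Cl)c1c(O)cc(Cl)oc1=O | intermediate (not isolated)
3 | 6-chloro-4-hydroxy-2-oxo-2H-pyran-3-carboxylic acid | O=C(O)c1c(O)cc(Cl)oc1=O | intermediate (not isolated)
4 | 6-chloro-4-hydroxy-2H-pyran-2-one | O=c1cc(O)cc(Cl)o1 | intermediate
5 | 6-chloro-4-methoxy-2H-pyran-2-one | COc1cc(=O)oc(Cl)c1 | intermediate
6 | olivetol (5-pentylbenzene-1,3-diol) | CCCCCc1cc(O)cc(O)c1 | starting material
7 | 1,3-dimethoxy-5-pentylbenzene | CCCCCc1cc(OC)cc(OC)c1 | intermediate
8 | N-[(2,4-dimethoxy-6-pentylphenyl)methylidene]-N-methylmethanaminium chloride | CCCCCc1cc(OC)cc(OC)c1C=[N+](C)C.[Cl-] | intermediate (not isolated)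
9 | 2,4-dimethoxy-6-pentylbenzaldehyde | CCCCCc1cc(OC)cc(OC)c1C=O | intermediate
10 | 2,4-dimethoxy-6-pentylphenyl formate | CCCCCc1cc(OC)cc(OC)c1OC=O | intermediate (not isolated)
11 | 2,4-dimethoxy-6-pentylphenol | CCCCCc1cc(OC)cc(OC)c1O | intermediate
12 | 6-(2,4-dimethoxy-6-pentylphenoxy)-4-methoxy-2H-pyran-2-one | COc1cc(=O)oc(Oc2c(OC)cc(OC)cc2CCCCC)c1 | intermediate
13 | 1-heptyne | CCCCCC#C | starting material
14 | (Z)-1,2-dichloroethene | Cl/C=C\Cl | starting material
15 | (Z)-1-chloronon-1-en-3-yne | Cl/C=C\C#CCCCCC | intermediate
16 | nona-1,3-diyne | C#CC#CCCCCC | intermediate (not isolated)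
17 | lithium nona-1,3-diyn-1-ide | [Li]C#CC#CCCCCC | intermediate (not isolated)
18 | methyl deca-2,4-diynoate | CCCCCC#CC#CC(=O)OC | intermediate
19 | methyl 1-(2,4-dimethoxy-6-pentylphenoxy)-5-(hept-1-yn-1-yl)-8-methoxy-3-oxo-2-oxabicyclo[2.2.2]octa-5,7-diene-6-carboxylate (racemic, one enantiomer drawn) | O=C1O[C@]2(Oc3c(OC)cc(OC)cc3CCCCC)C=C(OC)[C@H]1C(C#CCCCCC)=C2C(=O)OC | intermediate (not isolated)
20 | methyl 2-(2,4-dimethoxy-6-pentylphenoxy)-6-(hept-1-yn-1-yl)-4-methoxybenzoate | CCCCCC#Cc1cc(OC)cc(Oc2c(OC)cc(OC)cc2CCCCC)c1C(=O)OC | intermediate
21 | 2-(2,4-dimethoxy-6-pentylphenoxy)-6-(hept-1-yn-1-yl)-4-methoxybenzoic acid | CCCCCC#Cc1cc(OC)cc(Oc2c(OC)cc(OC)cc2CCCCC)c1C(=O)O | intermediate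
22 | 8-(2,4-dimethoxy-6-pentylphenoxy)-6-methoxy-3-pentyl-1H-isochromen-1-one | CCCCCc1cc2cc(OC)cc(Oc3c(OC)cc(OC)cc3CCCCC)c2c(=O)o1 | intermediate
23 | 8-(2,4-dihydroxy-6-pentylphenoxy)-6-hydroxy-3-pentyl-1H-isochromen-1-one | CCCCCc1cc2cc(O)cc(Oc3c(O)cc(O)cc3CCCCC)c2c(=O)o1 | target

## Step count and least certain steps

Total: 12 steps. Longest linear sequence: 8 steps (6 → 7 → 9 → 11 → 12 → 20 → 21 → 22 → 23; steps 3, 4, 5, 6, 9, 10, 11 and 12).

Step 9 (key step). The most likely failure is thermal oligomerisation of the diynoate outrunning a cycloaddition that is slowed by the doubly ortho-substituted aryloxy group at C6. Less likely is partial loss of orientation or reaction at the distal triple bond. The fallback sets out from 12. It is heated with the smaller and more electrophilic dienophile methyl 3-bromoprop-2-ynoate F1, made from methyl propiolate with N-bromosuccinimide and catalytic AgNO3 in acetone. The same orientation rule should give, through methyl 5-bromo-1-(2,4-dimethoxy-6-pentylphenoxy)-8-methoxy-3-oxo-2-oxabicyclo[2.2.2]octa-5,7-diene-6-carboxylate F2 and loss of CO2, methyl 2-bromo-6-(2,4-dimethoxy-6-pentylphenoxy)-4-methoxybenzoate F3. Sonogashira coupling of this bromide with 13 (PdCl2(PPh3)2, CuI, Et3N, DMF, 70 °C) returns to the route at 20.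

Step 6. The phenoxide may react in unwanted ways: displacement of methoxide at C4, ring opening that is made irreversible by traces of water, or air oxidation of the electron-rich phenoxide before it couples. The fallback reverses the order of events and sets out from 5. Cycloaddition of 5 with 18 under the conditions of step 9 should give, through methyl 1-chloro-5-(hept-1-yn-1-yl)-8-methoxy-3-oxo-2-oxabicyclo[2.2.2]octa-5,7-diene-6-carboxylate F4, the chloroarene methyl 2-chloro-6-(hept-1-yn-1-yl)-4-methoxybenzoate F5. Palladium-catalysed diaryl ether coupling of this chloride with 11 (Pd(OAc)2, t-BuXPhos, K3PO4, toluene, 100 °C) returns at 20. This accepts a hindered arylation, which is why it is only the reserve.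

Step 11. Ring closure may go partly 5-exo, to an alkylidene phthalide, if the steric pressure of the neighbouring aryloxy group twists the carboxyl out of the ring plane. The fallback sets out from 21. Iodolactonisation (I2, NaHCO3, MeCN, rt), which strongly prefers the 6-endo mode through the iodonium ion, should give 8-(2,4-dimethoxy-6-pentylphenoxy)-4-iodo-6-methoxy-3-pentyl-1H-isochromen-1-one F6. Reductive removal of iodine (Pd(OAc)2, PPh3, HCO2Na, DMF, 80 °C) returns at 22 and would also remove any iodine introduced on ring C.

Step 8. Trouble may come from incomplete elimination, from a second addition of the diynide to the newly formed ester, or from base-induced propargyl–allenyl isomerisation of the diyne. The fallback sets out from 13. Bromination (N-bromosuccinimide, AgNO3 cat., acetone) gives 1-bromohept-1-yne F7. Cadiot–Chodkiewicz coupling with propiolic acid (CuCl cat., NH2OH·HCl, aq. EtNH2, MeOH, 0 °C), in which the carboxylate form resists amine addition, gives deca-2,4-diynoic acid F8. Esterification (MeI, KHCO3, DMF, rt) returns at 18.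

Step 5. The peracid may oxidise the electron-rich ring, or hydride may migrate in place of aryl, which would give a benzoic acid. The fallback sets out from 7 and bypasses 9. Bromination para to a methoxy group (N-bromosuccinimide, MeCN, 0 °C) gives 1-bromo-2,4-dimethoxy-6-pentylbenzene F9. Palladium-catalysed hydroxylation (Pd2(dba)3, t-BuXPhos, KOH, 1,4-dioxane/H2O, 100 °C) returns at 11.

## Further compounds

F1 | step 9 | methyl 3-bromoprop-2-ynoate | BrC#CC(=O)OC
F2 | step 9 | methyl 5-bromo-1-(2,4-dimethoxy-6-pentylphenoxy)-8-methoxy-3-oxo-2-oxabicyclo[2.2.2]octa-5,7-diene-6-carboxylate (racemic, one enantiomer drawn, not isolated) | O=C1O[C@]2(Oc3c(OC)cc(OC)cc3CCCCC)C=C(OC)[C@H]1C(Br)=C2C(=O)OC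
F3 | step 9 | methyl 2-bromo-6-(2,4-dimethoxy-6-pentylphenoxy)-4-methoxybenzoate | COC(=O)c1c(Br)cc(OC)cc1Oc1c(OC)cc(OC)cc1CCCCC
F4 | step 6 | methyl 1-chloro-5-(hept-1-yn-1-yl)-8-methoxy-3-oxo-2-oxabicyclo[2.2.2]octa-5,7-diene-6-carboxylate (racemic, one enantiomer drawn, not isolated) | O=C1O[C@]2(Cl)C=C(OC)[C@H]1C(C#CCCCCC)=C2C(=O)OC
F5 | step 6 | methyl 2-chloro-6-(hept-1-yn-1-yl)-4-methoxybenzoate | CCCCCC#Cc1cc(OC)cc(Cl)c1C(=O)OC
F6 | step 11 | 8-(2,4-dimethoxy-6-pentylphenoxy)-4-iodo-6-methoxy-3-pentyl-1H-isochromen-1-one | CCCCCc1oc(=O)c2c(Oc3c(OC)cc(OC)cc3CCCCC)cc(OC)cc2c1I
F7 | step 8 | 1-bromohept-1-yne | CCCCCC#CBr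
F8 | step 8 | deca-2,4-diynoic acid | CCCCCC#CC#CC(=O)O
F9 | step 5 | 1-bromo-2,4-dimethoxy-6-pentylbenzene | CCCCCc1cc(OC)cc(OC)c1Br
A1 | alternative 1 | methyl 3-[(6-methoxy-1-oxo-3-pentyl-1H-isochromen-8-yl)oxy]-4,6-dioxo-2-pentylcyclohexane-1-carboxylate (racemic, all-trans, one enantiomer drawn) | COC(=O)[C@@H]1C(=O)CC(=O)[C@H](Oc2cc(OC)cc3cc(CCCCC)oc(=O)c23)[C@H]1CCCCC
A2 | alternative 1 | (3Z)-3-[(6-methoxy-1-oxo-3-pentyl-1H-isochromen-8-yl)oxy]non-3-en-2-one | CCCCC/C=C(\Oc1cc(OC)cc2cc(CCCCC)oc(=O)c12)C(C)=O
A3 | alternative 1 | dimethyl malonate | COC(=O)CC(=O)OC
A4 | alternative 1 | 8-hydroxy-6-methoxy-3-pentyl-1H-isochromen-1-one | CCCCCc1cc2cc(OC)cc(O)c2c(=O)o1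
A5 | alternative 2 | methyl 2-(2,4-dimethoxy-6-pentylphenoxy)-4-hydroxy-6-[(2-pentyl-1,3-dioxolan-2-yl)methyl]benzoate | COC(=O)c1c(CC2(CCCCC)OCCO2)cc(O)cc1Oc1c(OC)cc(OC)cc1CCCCC
A6 | alternative 2 | methyl (3E)-3-(2,4-dimethoxy-6-pentylphenoxy)-5,7-dioxo-8-(2-pentyl-1,3-dioxolan-2-yl)oct-3-enoate | COC(=O)C/C(Oc1c(OC)cc(OC)cc1CCCCC)=C\C(=O)CC(=O)CC1(CCCCC)OCCO1
A7 | alternative 3 | 8-(2,4-dihydroxy-6-pentylphenoxy)-6-methoxy-3-pentyl-1H-isochromen-1-one | CCCCCc1cc2cc(OC)cc(Oc3c(O)cc(O)cc3CCCCC)c2c(=O)o1
A8 | alternative 3 | 6-methoxy-8-[(4-oxo-6-pentyl-4H-pyran-2-yl)methoxy]-3-pentyl-1H-isochromen-1-one | CCCCCc1cc(=O)cc(COc2cc(OC)cc3cc(CCCCC)oc(=O)c23)o1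
A9 | alternative 3 | 1-[(6-methoxy-1-oxo-3-pentyl-1H-isochromen-8-yl)oxy]undecane-2,4,6-trione | CCCCCC(=O)CC(=O)CC(=O)COc1cc(OC)cc2cc(CCCCC)oc(=O)c12
A10 | alternative 3 | 2-(bromomethyl)-6-pentyl-4H-pyran-4-one | CCCCCc1cc(=O)cc(CBr)o1
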